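## Structural features

The target is a linear tridepside with no stereocenter: three benzene rings (A, B and C) are joined head to tail by two aryl ester bonds. Each ring carries a carbonyl carbon on C1, a hydroxyl on C2 and a methyl group on C6 (the same locants are used for all three rings). Ring A is a 2,4-dihydroxy-5-methoxy-6-methylbenzoyl unit whose carbonyl is esterified by the oxygen on C4 of ring B; the ring B carbonyl is esterified by the oxygen on C4 of ring C, and ring C ends in a free carboxylic acid. Because there is no stereochemistry, the problem is one of regiochemistry and chemoselectivity: four phenolic hydroxyls, one methyl ether and one acid must be told apart so that exactly two oxygens are acylated. The fragile parts are the two aryl esters (cleavage and acyl transfer under basic or nucleophilic conditions), the salicylic-type acid of ring C (decarboxylation on heating) and the electron-rich ring A (oxidation). The classical difficulty is steric, since every acyl carbon lies between two ortho substituents and ester formation at such acids is slow and needs protected ortho hydroxyls. The feature exploited here is that each acyl carbon is flanked by a methyl group (C6) and a hydroxyl (C2): once the three C2 oxygens are left out, each carbonyl has exactly one ortho C–H bond, the acids are only singly ortho-substituted, and the three carbonyl oxygens can direct a late oxygenation of C2 in rings A, B and C.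

## Logic of the disconnections

**20 to 18.** The O–CH2 bond of the ester on the ring C carboxyl is cut. The acid must be masked during assembly and during the oxidation, where a free acid would become a reactive mixed anhydride. The mask has to survive a hot, strongly acidic anhydride medium and a strong oxidant, and it has to leave under neutral conditions that spare two aryl esters. A 4-nitrobenzyl group is therefore carried in 18; a plain benzyl group would be open to acidolysis and benzylic oxidation in that medium. The forward step must run at room temperature, because the product acid decarboxylates easily.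

**18 to 15.** The three aryl C–O bonds at C2 of rings A, B and C are cut. This removes three of the four phenols, so nothing needs to be differentiated, and it turns three doubly ortho-substituted acids into singly substituted ones. The forward step must oxygenate the single ortho C–H bond next to each carbonyl, three times in one molecule, without touching the positions beside the ester oxygens or the methoxy-bearing ring. The ring A hydroxyl of 15 is left free on purpose, because it is acylated in the flask before any oxidant is added.

**15 to 14, then 13 plus 7.** The O–Si bond on ring A is cut, then the ester bond between the ring A carbonyl and the C4 oxygen of ring B. This splits the molecule into a one-ring acid and a two-ring phenol. The forward coupling needs the phenol of 7 to be the only nucleophile, which is why the ring A hydroxyl is silylated in 13. The silyl group must then come off without fluoride or a phenoxide attacking the esters.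

**7 to 6, then 3 plus 5.** The same O–Si and ester cuts are applied between rings B and C. Both halves derive from one hydroxy acid, so the gain is a single building block for two rings. The demand is the same as above: one free phenol (in 3) and one free acid (in 5).

**13 to 10 to 9 to 8.** The bond between C1 of ring A and the carboxyl carbon is cut (carboxylation of an aryl metal), then the O–Si bond, then the C–Br bond. In 8 the position para to the hydroxyl is the most activated and lies next to the methyl group, which is exactly where the carboxyl carbon must go. The forward steps need para-selective bromination and a halogen–metal exchange that tolerates the aryl silyl ether.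

**3 to 1 plus 2; 5 to 1.** The ester O–CH2 bond of 3 and the O–Si bond of 5 are cut, so that 1 supplies both ring B and ring C. The forward steps need carboxylate alkylation in the presence of a free phenol, and selective hydrolysis of a silyl ester next to an aryl silyl ether.

## Other disconnections considered

Alternative 1: Ring A is assembled from two acyclic pieces by cutting its C1–C6 and C3–C4 bonds, and it is aromatized only late.
- **Forward key step.** The enolate of tert-butyl acetoacetate A1 would add through its central carbon to the β-carbon of methyl (Z)-2-methoxybut-2-enoate A2 in a Michael addition. The acetyl methyl carbon of the A1 unit would then close onto the methyl ester of the A2 unit in a Claisen condensation, giving the cyclic dione A3. Heating A3 with the C4 hydroxyl of a ring B unit would exchange the tert-butyl ester for the aryl ester in a thermal acyl transfer, and a dehydrogenation would then aromatize ring A.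
- **In favour.** A1 is a cheap bulk chemical. The C2 and C4 oxygens stem from the two dione carbonyls and the methoxy and methyl groups from A2, so the substitution pattern of ring A is fixed by construction; on regiochemical certainty for ring A this is better than the chosen plan. The thermal ester exchange forms the hindered ester between rings A and B without activating a doubly ortho-substituted acid, which equals the chosen plan on that point. Every step belongs to an established reaction class, which is better than the chosen plan on precedent.
- **Against.** A2 is a poor Michael acceptor (donor on the α-carbon, substituent on the β-carbon). The dehydrogenation would have to be carried out on a molecule that already holds depside esters. Acid-promoted loss of the C5 methoxy group would also aromatize the ring and delete that substituent.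
- **Comparison.** Only ring A is addressed. Rings B and C would still have to be brought in with their C2 hydroxyls protected and differentiated, so the step count would be clearly higher than for the route through 15 and 18. The diastereomers of A3 are erased on aromatization, so neither plan has a lasting stereochemical problem and the two are equal there.

Alternative 2: Ring A is formed by cutting its C1–C2 bond; the precursor is a four-membered ring ketone whose C2–C5 bond opens first.
- **Forward key step.** Heating the racemic cyclobutenone A4 would open the four-membered ring in a four-electron electrocyclic step. The ketene carbon so formed would bond to the ester-bearing alkene carbon in a six-electron electrocyclization, and enolization would give the phenol A5.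
- **In favour.** All five substituents of ring A are placed without ambiguity, and the three oxygens arrive differentiated in A5 (free hydroxyl on C2, isopropyl ether on C4, methyl ether on C5); this is better than the chosen plan on regiochemical certainty. The step is thermal and needs no reagent, so no oxidant comes near the electron-rich ring, which is also better than the chosen plan. The reaction class is established.
- **Against.** The preparation of A4 requires the addition of a β-metalated crotonate ester to a squaric acid derivative and the O-methylation of a tertiary alkoxide. After A5, the tert-butyl ester must be cleaved to a doubly ortho-substituted salicylic acid, and its esterification with the ring B phenol is exactly the sluggish coupling that the chosen plan avoids. The isopropyl ether must later be removed with a Lewis acid beside two aryl esters and a methyl ether.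
- **Comparison.** Rings B and C would still need their C2 hydroxyls and protecting groups, so the route would be longer. The stereocenter of A4 disappears in A5, so the two plans are equal on stereochemistry.

Alternative 3: Ring B is grown on the ester of ring C by cutting its C1–C2, C2–C3, C4–C5 and C5–C6 bonds.
- **Forward key step.** Irradiation of the diazoketone A6 would trigger a Wolff rearrangement with alkenyl shift. The ketene so formed would add (2+2) to the siloxyalkyne A7, and four-electron opening of the four-membered ring followed by six-electron closure would give the didepside A8.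
- **In favour.** Ring B is formed with the hindered ester to ring C already in place. The oxygens of A8 arrive differentiated, the C2 hydroxyl free and the C4 oxygen silylated, which is what the next acylation by ring A needs. Placing these oxygens by construction is better than relying on C–H site selectivity, and the benzannulation is an established reaction class, which is better than the chosen plan on precedent.
- **Against.** A6 combines a diazoketone with an electron-poor alkene, which invites dipolar cycloaddition. The ketene derived from A6 is electron-poor, and A7 is a sensitive terminal siloxyalkyne. Ring A must still be attached as a fully oxygenated, doubly ortho-substituted acid with protected hydroxyls, and ring C needs benzyl protection from the start.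
- **Comparison.** A photochemical step is harder to scale than the thermal oxygenation of 15, and the overall route would be much longer. Both plans are free of stereochemical issues, so they are equal on that count.

Key step: step 10

Remark on the chemistry: a 4-nitrobenzyl ester is chosen as the carboxyl mask of ring C, because a plain benzyl ester would be at risk of acidolysis and benzylic oxidation in hot CF3CO2H with K2S2O8; the carbon skeleton and the three bonds formed in the key step are unaffected by this choice.

## Steps

Step 1
Reactants: 1 4-hydroxy-2-methylbenzoic acid; 2 4-nitrobenzyl bromide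
Product: 3 4-nitrobenzyl 4-hydroxy-2-methylbenzoate
Conditions: KHCO3, DMF, 40 °C
Reagents that add atoms: none
Why: Carboxylate O-alkylation (SN2 at a benzylic bromide); KHCO3 deprotonates only the carboxylic acid and leaves the much less acidic phenol protonated, so the ester forms without ether formation.

Step 2
Reactants: 1 4-hydroxy-2-methylbenzoic acid
Product: 5 4-[(tert-butyldimethylsilyl)oxy]-2-methylbenzoic acid, via bis-silyl derivative 4 (not isolated)
Conditions: TBSCl, imidazole, DMF, rt; then AcOH/THF/H2O, rt
Reagents that add atoms: tert-butyldimethylsilyl chloride, CC(C)(C)[Si](C)(C)Cl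
Why: Silylation of both acidic sites followed by selective hydrolysis of the far more labile silyl ester, a standard protection sequence; the aryl silyl ether is stable to aqueous acetic acid.

Step 3
Reactants: 3 4-nitrobenzyl 4-hydroxy-2-methylbenzoate; 5 4-[(tert-butyldimethylsilyl)oxy]-2-methylbenzoic acid
Product: 6 4-nitrobenzyl 4-({4-[(tert-butyldimethylsilyl)oxy]-2-methylbenzoyl}oxy)-2-methylbenzoate
Conditions: DCC, DMAP (cat.), CH2Cl2, 0 °C to rt
Reagents that add atoms: none
Why: Steglich esterification; the acid has only one ortho substituent, so the acylpyridinium intermediate forms readily and is captured by the single free phenol.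

Step 4
Reactants: 6 4-nitrobenzyl 4-({4-[(tert-butyldimethylsilyl)oxy]-2-methylbenzoyl}oxy)-2-methylbenzoate
Product: 7 4-nitrobenzyl 4-[(4-hydroxy-2-methylbenzoyl)oxy]-2-methylbenzoate
Conditions: HF·pyridine, pyridine, THF, 0 °C to rt
Reagents that add atoms: none
Why: Fluoride-mediated desilylation driven by the strong Si–F bond; the mildly acidic reagent keeps the liberated phenol protonated, so neither the aryl ester nor the nitrobenzyl ester is attacked.

Step 5
Reactants: 8 2-methoxy-3-methylphenol
Product: 9 4-bromo-2-methoxy-3-methylphenol
Conditions: NBS, MeCN, −20 to 0 °C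
Reagents that add atoms: N-bromosuccinimide, O=C1CCC(=O)N1Br
Why: Electrophilic aromatic bromination; the hydroxyl is the strongest activator and directs para, the flanked methoxy group is twisted out of conjugation, and NBS in acetonitrile favours para over ortho attack.

Step 6
Reactants: 9 4-bromo-2-methoxy-3-methylphenol
Product: 10 (4-bromo-2-methoxy-3-methylphenoxy)(tert-butyl)dimethylsilane
Conditions: TBSCl, imidazole, DMF, rt
Reagents that add atoms: tert-butyldimethylsilyl chloride, CC(C)(C)[Si](C)(C)Cl
Why: Standard silylation of a phenol; it removes the acidic proton before the organolithium step and later keeps the ring A oxygen from competing in the esterification.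

Step 7
Reactants: 10 (4-bromo-2-methoxy-3-methylphenoxy)(tert-butyl)dimethylsilane
Product: 13 4-[(tert-butyldimethylsilyl)oxy]-3-methoxy-2-methylbenzoic acid, via aryllithium 11 (not isolated), via lithium carboxylate 12 (not isolated)
Conditions: n-BuLi, THF, −78 °C; CO2, −78 °C to rt; then cold 1 M HCl to pH 3
Reagents that add atoms: carbon dioxide, O=C=O
Why: Bromine–lithium exchange followed by carboxylation of the aryllithium; exchange at −78 °C is faster than attack on the silyl ether, and the silyl group para to the metal cannot migrate to carbon.

Step 8
Reactants: 13 4-[(tert-butyldimethylsilyl)oxy]-3-methoxy-2-methylbenzoic acid; 7 4-nitrobenzyl 4-[(4-hydroxy-2-methylbenzoyl)oxy]-2-methylbenzoate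
Product: 14 4-nitrobenzyl 4-{[4-({4-[(tert-butyldimethylsilyl)oxy]-3-methoxy-2-methylbenzoyl}oxy)-2-methylbenzoyl]oxy}-2-methylbenzoate
Conditions: DCC, DMAP (cat.), CH2Cl2, 0 °C to rt
Reagents that add atoms: none
Why: Second Steglich esterification at a singly ortho-substituted acid; the phenol of 7 is the only nucleophile present and the existing aryl ester is inert to the acylpyridinium intermediate.

Step 9
Reactants: 14 4-nitrobenzyl 4-{[4-({4-[(tert-butyldimethylsilyl)oxy]-3-methoxy-2-methylbenzoyl}oxy)-2-methylbenzoyl]oxy}-2-methylbenzoate
Product: 15 4-nitrobenzyl 4-({4-[(4-hydroxy-3-methoxy-2-methylbenzoyl)oxy]-2-methylbenzoyl}oxy)-2-methylbenzoate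
Conditions: HF·pyridine, pyridine, THF, 0 °C to rt
Reagents that add atoms: none
Why: Fluoride-mediated desilylation as in step 4; under these non-basic conditions the two aryl esters cannot be scrambled by a phenoxide.

Step 10
Reactants: 15 4-nitrobenzyl 4-({4-[(4-hydroxy-3-methoxy-2-methylbenzoyl)oxy]-2-methylbenzoyl}oxy)-2-methylbenzoate
Product: 18 4-nitrobenzyl 4-({4-[(2,4-dihydroxy-5-methoxy-6-methylbenzoyl)oxy]-2-hydroxy-6-methylbenzoyl}oxy)-2-hydroxy-6-methylbenzoate, via ring A trifluoroacetate 16 (not isolated), via tetrakis(trifluoroacetate) 17 (not isolated)
Conditions: (CF3CO)2O/CF3CO2H, rt; then [RuCl2(p-cymene)]2 (10 mol%), K2S2O8 (4.5 equiv), 80 °C, sealed tube; then THF/H2O, rt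
Reagents that add atoms: trifluoroacetic acid, OC(=O)C(F)(F)F (as trifluoroacetate it supplies the three new oxygen atoms); trifluoroacetic anhydride, O=C(OC(=O)C(F)(F)F)C(F)(F)F (trifluoroacetyl groups of 16 and 17 only, lost again on hydrolysis)
Why: Proposed new method: a threefold carbonyl-directed ortho C–H oxygenation of a tridepside, whose closest known reaction type is the ester-directed ortho-hydroxylation of simple alkyl benzoates with [RuCl2(p-cymene)]2 and an oxidant in CF3CO2H/(CF3CO)2O, here extended to aryl ester directing groups and to three sites in one molecule. The anhydride first acylates the ring A hydroxyl (16); each ester carbonyl oxygen then binds a divalent ruthenium trifluoroacetate, and carboxylate-assisted metalation of the only ortho C–H bond gives a five-membered ruthenacycle. K2S2O8 oxidizes this to tetravalent ruthenium, and C–O reductive elimination releases the aryl trifluoroacetate and regenerates divalent ruthenium; no ring is closed and no stereocenter is formed. The selectivity required is for C2 of each ring over the positions beside the ester oxygens of rings B and C (six-membered chelate) and over C3 of ring A. It should be secured by the ortho methyl groups, which leave one ortho C–H per carbonyl, by the preference for the five-membered chelate of a carbonyl conjugated with its acyl ring (the O-aryl ring is twisted out of the ester plane), and by the electron-poor trifluoroacetyl carbonyl on ring A, which is a poor donor. Each oxygenated ring becomes a doubly ortho-substituted, trifluoroacetoxy-deactivated benzoate with no ortho C–H left, which should stop over-oxidation, while the 4-nitrobenzyl ester should resist hot CF3CO2H and benzylic oxidation. Water finally hydrolyses the four aryl trifluoroacetates of 17.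

Step 11
Reactants: 18 4-nitrobenzyl 4-({4-[(2,4-dihydroxy-5-methoxy-6-methylbenzoyl)oxy]-2-hydroxy-6-methylbenzoyl}oxy)-2-hydroxy-6-methylbenzoate
Product: 20 4-({4-[(2,4-dihydroxy-5-methoxy-6-methylbenzoyl)oxy]-2-hydroxy-6-methylbenzoyl}oxy)-2-hydroxy-6-methylbenzoic acid, via 4-aminobenzyl ester 19 (not isolated)
Conditions: H2 (1 atm), Pd/C (10 wt% Pd on carbon), THF/EtOAc, rt; cold dilute HCl wash
Reagents that add atoms: none
Why: Catalytic hydrogenation reduces the nitro group and hydrogenolyses the benzylic C–O bond of the resulting aminobenzyl ester; aryl esters, phenols and the aryl methyl ether are inert to H2 over palladium at room temperature, and no heat is applied to the decarboxylation-prone acid.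

## Compound list

1 | 4-hydroxy-2-methylbenzoic acid | Cc1cc(O)ccc1C(=O)O | starting material
2 | 4-nitrobenzyl bromide [1-(bromomethyl)-4-nitrobenzene] | O=[N+]([O-])c1ccc(CBr)cc1 | starting material
3 | 4-nitrobenzyl 4-hydroxy-2-methylbenzoate | Cc1cc(O)ccc1C(=O)OCc1ccc([N+](=O)[O-])cc1 | intermediate
4 | tert-butyldimethylsilyl 4-[(tert-butyldimethylsilyl)oxy]-2-methylbenzoate | Cc1cc(O[Si](C)(C)C(C)(C)C)ccc1C(=O)O[Si](C)(C)C(C)(C)C | intermediate
5 | 4-[(tert-butyldimethylsilyl)oxy]-2-methylbenzoic acid | Cc1cc(O[Si](C)(C)C(C)(C)C)ccc1C(=O)O | intermediate
6 | 4-nitrobenzyl 4-({4-[(tert-butyldimethylsilyl)oxy]-2-methylbenzoyl}oxy)-2-methylbenzoate | Cc1cc(O[Si](C)(C)C(C)(C)C)ccc1C(=O)Oc1cc(C)c(C(=O)OCc2ccc([N+](=O)[O-])cc2)cc1 | intermediate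
7 | 4-nitrobenzyl 4-[(4-hydroxy-2-methylbenzoyl)oxy]-2-methylbenzoate | Cc1cc(O)ccc1C(=O)Oc1cc(C)c(C(=O)OCc2ccc([N+](=O)[O-])cc2)cc1 | intermediate
8 | 2-methoxy-3-methylphenol | COc1c(C)cccc1O | starting material
9 | 4-bromo-2-methoxy-3-methylphenol | COc1c(O)ccc(Br)c1C | intermediate
10 | (4-bromo-2-methoxy-3-methylphenoxy)(tert-butyl)dimethylsilane | COc1c(O[Si](C)(C)C(C)(C)C)ccc(Br)c1C | intermediate
11 | {4-[(tert-butyldimethylsilyl)oxy]-3-methoxy-2-methylphenyl}lithium | COc1c(O[Si](C)(C)C(C)(C)C)ccc([Li])c1C | intermediate
12 | lithium 4-[(tert-butyldimethylsilyl)oxy]-3-methoxy-2-methylbenzoate | COc1c(O[Si](C)(C)C(C)(C)C)ccc(C(=O)[O-])c1C.[Li+] | intermediate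
13 | 4-[(tert-butyldimethylsilyl)oxy]-3-methoxy-2-methylbenzoic acid | COc1c(O[Si](C)(C)C(C)(C)C)ccc(C(=O)O)c1C | intermediate
14 | 4-nitrobenzyl 4-{[4-({4-[(tert-butyldimethylsilyl)oxy]-3-methoxy-2-methylbenzoyl}oxy)-2-methylbenzoyl]oxy}-2-methylbenzoate | COc1c(O[Si](C)(C)C(C)(C)C)ccc(C(=O)Oc2cc(C)c(C(=O)Oc3cc(C)c(C(=O)OCc4ccc([N+](=O)[O-])cc4)cc3)cc2)c1C | intermediate
15 | 4-nitrobenzyl 4-({4-[(4-hydroxy-3-methoxy-2-methylbenzoyl)oxy]-2-methylbenzoyl}oxy)-2-methylbenzoate (key-step precursor) | COc1c(O)ccc(C(=O)Oc2cc(C)c(C(=O)Oc3cc(C)c(C(=O)OCc4ccc([N+](=O)[O-])cc4)cc3)cc2)c1C | intermediate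
16 | 4-nitrobenzyl 4-{[4-({3-methoxy-2-methyl-4-[(trifluoroacetyl)oxy]benzoyl}oxy)-2-methylbenzoyl]oxy}-2-methylbenzoate | COc1c(OC(=O)C(F)(F)F)ccc(C(=O)Oc2cc(C)c(C(=O)Oc3cc(C)c(C(=O)OCc4ccc([N+](=O)[O-])cc4)cc3)cc2)c1C | intermediate
17 | tetrakis(trifluoroacetate) of 18 (trifluoroacetyl on the C2 and C4 oxygens of ring A and on the C2 oxygens of rings B and C) | COc1c(OC(=O)C(F)(F)F)cc(OC(=O)C(F)(F)F)c(C(=O)Oc2cc(C)c(C(=O)Oc3cc(C)c(C(=O)OCc4ccc([N+](=O)[O-])cc4)c(OC(=O)C(F)(F)F)c3)c(OC(=O)C(F)(F)F)c2)c1C | intermediate
18 | 4-nitrobenzyl 4-({4-[(2,4-dihydroxy-5-methoxy-6-methylbenzoyl)oxy]-2-hydroxy-6-methylbenzoyl}oxy)-2-hydroxy-6-methylbenzoate (key-step product) | COc1c(O)cc(O)c(C(=O)Oc2cc(C)c(C(=O)Oc3cc(C)c(C(=O)OCc4ccc([N+](=O)[O-])cc4)c(O)c3)c(O)c2)c1C | intermediate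
19 | 4-aminobenzyl 4-({4-[(2,4-dihydroxy-5-methoxy-6-methylbenzoyl)oxy]-2-hydroxy-6-methylbenzoyl}oxy)-2-hydroxy-6-methylbenzoate | COc1c(O)cc(O)c(C(=O)Oc2cc(C)c(C(=O)Oc3cc(C)c(C(=O)OCc4ccc(N)cc4)c(O)c3)c(O)c2)c1C | intermediate
20 | 4-({4-[(2,4-dihydroxy-5-methoxy-6-methylbenzoyl)oxy]-2-hydroxy-6-methylbenzoyl}oxy)-2-hydroxy-6-methylbenzoic acid | COc1c(O)cc(O)c(C(=O)Oc2cc(C)c(C(=O)Oc3cc(C)c(C(=O)O)c(O)c3)c(O)c2)c1C | target

## Step count and least certain steps

Total: 11 steps. Longest linear sequence: 7 steps (from 8 to 20 through steps 5, 6, 7, 8, 9, 10 and 11; the sequence from 1 through step 1 or 2 and then steps 3, 4, 8, 9, 10 and 11 is equally long).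

**Step 10 (key step, the proposed new method).**
What may go wrong: oxygenation may stop before all three sites have reacted, because aryl ester carbonyls bind the metal more weakly than alkyl ester carbonyls. Metalation may also go through the six-membered chelate at the positions beside the ester oxygens of rings B and C. The methoxy-bearing ring A may be degraded by the oxidant, and the aryl esters may undergo acyl exchange in the hot anhydride medium.

Fallback (known chemistry), from 13, returning at 20: the C2 oxygen is introduced on one ring only, on a simple alkyl benzoate, and the doubly ortho-substituted acids are then joined by the classical mixed-anhydride depside method. Fischer esterification of 13 with loss of the silyl group (MeOH, H2SO4, reflux) would give methyl 4-hydroxy-3-methoxy-2-methylbenzoate F1. One ester-directed ortho-hydroxylation of this alkyl benzoate, the substrate class for which the reaction is established ([RuCl2(p-cymene)]2, K2S2O8, CF3CO2H/(CF3CO)2O, 80 °C, then water), would pass through methyl 3-methoxy-2-methyl-4-[(trifluoroacetyl)oxy]benzoate F2 and methyl 3-methoxy-2-methyl-4,6-bis[(trifluoroacetyl)oxy]benzoate F3 to methyl 4,6-dihydroxy-3-methoxy-2-methylbenzoate F4. Benzylation (benzyl bromide, K2CO3, DMF) would give methyl 4,6-bis(benzyloxy)-3-methoxy-2-methylbenzoate F5, and saponification of the hindered ester (KOH, aqueous DMSO, 90 °C, then acid) would give 4,6-bis(benzyloxy)-3-methoxy-2-methylbenzoic acid F6. Treatment of F6 with (CF3CO)2O in toluene at rt would give 4,6-bis(benzyloxy)-3-methoxy-2-methylbenzoic trifluoroacetic anhydride F7. This would acylate the non-chelated para hydroxyl of purchased 2,4-dihydroxy-6-methylbenzaldehyde to give 4-formyl-3-hydroxy-5-methylphenyl 4,6-bis(benzyloxy)-3-methoxy-2-methylbenzoate F8. Benzylation of the remaining phenol would give 3-(benzyloxy)-4-formyl-5-methylphenyl 4,6-bis(benzyloxy)-3-methoxy-2-methylbenzoate F9, and Pinnick oxidation (NaClO2, NaH2PO4, 2-methyl-2-butene, t-BuOH/H2O) would give 2-(benzyloxy)-4-{[4,6-bis(benzyloxy)-3-methoxy-2-methylbenzoyl]oxy}-6-methylbenzoic acid F10. Activation with (CF3CO)2O as before would give 2-(benzyloxy)-4-{[4,6-bis(benzyloxy)-3-methoxy-2-methylbenzoyl]oxy}-6-methylbenzoic trifluoroacetic anhydride F11. This would acylate the para hydroxyl of benzyl 2,4-dihydroxy-6-methylbenzoate F12 (from purchased 2,4-dihydroxy-6-methylbenzoic acid, benzyl bromide, KHCO3, DMF) to give benzyl 4-[(2-(benzyloxy)-4-{[4,6-bis(benzyloxy)-3-methoxy-2-methylbenzoyl]oxy}-6-methylbenzoyl)oxy]-2-hydroxy-6-methylbenzoate F13. Hydrogenolysis of the four benzyl groups (H2, Pd/C, EtOAc, rt) would give 20.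

**Step 5.**
What may go wrong: attack ortho to the hydroxyl or a second bromination may compete, because the ring is strongly activated and the para position is flanked by the methyl group.

Fallback, from 8, returning at 10: the order of protection and halogenation is reversed so that the bulky silyl group shields the ortho position. Silylation of 8 (TBSCl, imidazole, DMF) would give tert-butyl(2-methoxy-3-methylphenoxy)dimethylsilane F14, and bromination of F14 (NBS, MeCN) para to the silyloxy group would give 10.

**Step 7.**
What may go wrong: the aryllithium may be protonated by adventitious moisture or alkylated by the 1-bromobutane formed in the exchange, and some silyl ether may be lost on acidification.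

Fallback, from 10, returning at 14: the organolithium and the free acid are bypassed by a palladium-catalysed carbonylative esterification of 10 with phenol 7 (Pd(OAc)2, Xantphos, Et3N, CO 1 atm, toluene, 90 °C). Oxidative addition to zerovalent palladium, CO insertion and capture of the acylpalladium by the phenol would give 14 directly, replacing steps 7 and 8. This fallback makes no new compound, F0.

**Step 11.**
What may go wrong: the reaction may stall at the aminobenzyl ester, the liberated aniline may take part in acyl transfer, and the acid may decarboxylate during concentration.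

Fallback, from 18, returning at 20: hydrogenation is replaced by an electron-transfer reduction with zinc dust in AcOH/THF/H2O at 0 °C to rt. The nitro group is reduced to the amine 19, which fragments by 1,6-elimination without hydrogen or palladium. This fallback makes no new compound, F0.

## Further compounds

F1 | step 10 | methyl 4-hydroxy-3-methoxy-2-methylbenzoate | COC(=O)c1ccc(O)c(OC)c1C
F2 | step 10 | methyl 3-methoxy-2-methyl-4-[(trifluoroacetyl)oxy]benzoate | COC(=O)c1ccc(OC(=O)C(F)(F)F)c(OC)c1C
F3 | step 10 | methyl 3-methoxy-2-methyl-4,6-bis[(trifluoroacetyl)oxy]benzoate | COC(=O)c1c(OC(=O)C(F)(F)F)cc(OC(=O)C(F)(F)F)c(OC)c1C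
F4 | step 10 | methyl 4,6-dihydroxy-3-methoxy-2-methylbenzoate | COC(=O)c1c(O)cc(O)c(OC)c1C
F5 | step 10 | methyl 4,6-bis(benzyloxy)-3-methoxy-2-methylbenzoate | COC(=O)c1c(OCc2ccccc2)cc(OCc2ccccc2)c(OC)c1C
F6 | step 10 | 4,6-bis(benzyloxy)-3-methoxy-2-methylbenzoic acid | OC(=O)c1c(OCc2ccccc2)cc(OCc2ccccc2)c(OC)c1C
F7 | step 10 | 4,6-bis(benzyloxy)-3-methoxy-2-methylbenzoic trifluoroacetic anhydride | COc1c(OCc2ccccc2)cc(OCc2ccccc2)c(C(=O)OC(=O)C(F)(F)F)c1C
F8 | step 10 | 4-formyl-3-hydroxy-5-methylphenyl 4,6-bis(benzyloxy)-3-methoxy-2-methylbenzoate | COc1c(OCc2ccccc2)cc(OCc2ccccc2)c(C(=O)Oc2cc(C)c(C=O)c(O)c2)c1C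
F9 | step 10 | 3-(benzyloxy)-4-formyl-5-methylphenyl 4,6-bis(benzyloxy)-3-methoxy-2-methylbenzoate | COc1c(OCc2ccccc2)cc(OCc2ccccc2)c(C(=O)Oc2cc(C)c(C=O)c(OCc3ccccc3)c2)c1C
F10 | step 10 | 2-(benzyloxy)-4-{[4,6-bis(benzyloxy)-3-methoxy-2-methylbenzoyl]oxy}-6-methylbenzoic acid | COc1c(OCc2ccccc2)cc(OCc2ccccc2)c(C(=O)Oc2cc(C)c(C(=O)O)c(OCc3ccccc3)c2)c1C
F11 | step 10 | 2-(benzyloxy)-4-{[4,6-bis(benzyloxy)-3-methoxy-2-methylbenzoyl]oxy}-6-methylbenzoic trifluoroacetic anhydride | COc1c(OCc2ccccc2)cc(OCc2ccccc2)c(C(=O)Oc2cc(C)c(C(=O)OC(=O)C(F)(F)F)c(OCc3ccccc3)c2)c1C
F12 | step 10 | benzyl 2,4-dihydroxy-6-methylbenzoate | Cc1cc(O)cc(O)c1C(=O)OCc1ccccc1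
F13 | step 10 | benzyl 4-[(2-(benzyloxy)-4-{[4,6-bis(benzyloxy)-3-methoxy-2-methylbenzoyl]oxy}-6-methylbenzoyl)oxy]-2-hydroxy-6-methylbenzoate | COc1c(OCc2ccccc2)cc(OCc2ccccc2)c(C(=O)Oc2cc(C)c(C(=O)Oc3cc(C)c(C(=O)OCc4ccccc4)c(O)c3)c(OCc3ccccc3)c2)c1C
F14 | step 5 | tert-butyl(2-methoxy-3-methylphenoxy)dimethylsilane | COc1c(C)cccc1O[Si](C)(C)C(C)(C)C
F0 | step 7 | none | none
F0 | step 11 | none | none
A1 | alternative 1 | tert-butyl acetoacetate | CC(=O)CC(=O)OC(C)(C)C
A2 | alternative 1 | methyl (Z)-2-methoxybut-2-enoate | C/C=C(\OC)C(=O)OC
A3 | alternative 1 | tert-butyl 5-methoxy-6-methyl-2,4-dioxocyclohexane-1-carboxylate (mixture of diastereomers) | COC1C(C)C(C(=O)OC(C)(C)C)C(=O)CC1=O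
A4 | alternative 2 | tert-butyl (E)-3-[1-methoxy-4-oxo-2-(propan-2-yloxy)cyclobut-2-en-1-yl]but-2-enoate (racemic) | COC1(/C(C)=C/C(=O)OC(C)(C)C)C(OC(C)C)=CC1=O
A5 | alternative 2 | tert-butyl 2-hydroxy-4-isopropoxy-5-methoxy-6-methylbenzoate | COc1c(OC(C)C)cc(O)c(C(=O)OC(C)(C)C)c1C
A6 | alternative 3 | 3-(benzyloxy)-4-[(benzyloxy)carbonyl]-5-methylphenyl (E)-5-diazo-3-methyl-4-oxopent-2-enoate | [N-]=[N+]=CC(=O)/C(C)=C/C(=O)Oc1cc(C)c(C(=O)OCc2ccccc2)c(OCc2ccccc2)c1
A7 | alternative 3 | (ethynyloxy)tri(propan-2-yl)silane | C#CO[Si](C(C)C)(C(C)C)C(C)C
A8 | alternative 3 | 3-(benzyloxy)-4-[(benzyloxy)carbonyl]-5-methylphenyl 2-hydroxy-6-methyl-4-{[tri(propan-2-yl)silyl]oxy}benzoate | CC(C)[Si](Oc1cc(C)c(C(=O)Oc2cc(C)c(C(=O)OCc3ccccc3)c(OCc3ccccc3)c2)c(O)c1)(C(C)C)C(C)C
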